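Readings and results are calculated with constants of no real substance, noise included.

East at 8.00 h shows 19.2 % of the substrates in the two species read, so my ledger needs an open line for the rest.

| flask | left-handed substrate | right-handed substrate | partner | remark | time |
|---|---|---|---|---|---|
| east | 0.099 M | 0.099 M | 1 equiv | run made earlier |  |
| south | 0.099 M | 0.099 M | 1.5 equiv | run made earlier |  |
| flask | 0.099 M | 0.099 M | 2.00 equiv |  | 10 h |

| run | time / h | achiral form / % | left-handed product / % |
|---|---|---|---|
| east | 0.100 | 17.3 | 2.6 |
| east | 0.250 | 26.2 | 4.0 |
| east | 0.833 | 22.6 | 8.9 |
| east | 2.50 | 7.2 | 15.2 |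
| east | 8.00 | 2.3 | 16.9 |
| south | 0.100 | 18.7 | 3.1 |
| south | 0.250 | 26.5 | 6.1 |
| south | 0.833 | 24.3 | 13.8 |
| south | 2.50 | 5.4 | 21.9 |
| south | 8.00 | 0 | 25.6 |

(each reading ± 1 percentage point)
- partner is single-handed; left-handed substrate and right-handed substrate are mirror images of each other, charged as a racemate, each of them at the stated concentration
- the handed part of partner does not stay in what it makes, so the products of the two hands are mirror images too
1. time, not beyond 10 h, at which the flask holds most achiral form
2. the amount of achiral form, in percent of the left-handed substrate and right-handed substrate together charged, at that time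
3. the first time at which achiral form reaches 8.4 %, in the same percent, in min

I book the substrates as the limiting reagent, since east's left-handed product at 8.00 h used about a third of its partner. The hands are mirror images, so I book half of the achiral form to the left-handed substrate and left-handed product as its second entry. I replace each curve by its mean: an amount at 0.250 h is a mean rate times that time, so a ratio of entries is a ratio of mean rates. Scaled to the flask's partner, east gives 0.611 and south 0.614. Their mean, 0.612, is the capture ratio: left-handed product made per left-handed substrate entering achiral form. The share of both hands reaching achiral form is then 0.810 in the flask and 0.883 in east. I therefore expect the flask's crest lower than east's, at 0.917 of it.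

The forecast gives 28 % at 0.42 h and 8.4 % at 2.2 min, and says “the peak creeps up slightly with partner”, where I expect a fall.

The flask gives 28.0 % at 0.370 h and reaches 8.4 % at 2.41 min.

    partner + left-handed substrate → left-handed product (k = 0.00130 M⁻¹ s⁻¹)
    partner + right-handed substrate → right-handed product (k = 1.00 × 10⁻⁴ M⁻¹ s⁻¹)
    left-handed substrate ⇌ achiral form (K = 1.70, k = 6.70 × 10⁻⁴ s⁻¹)
    right-handed substrate ⇌ achiral form (K = 1.70, k = 6.70 × 10⁻⁴ s⁻¹)
    achiral form → decomposed reagent (k = 4.00 × 10⁻⁴ s⁻¹)

East's crest without the scatter is 29.3 %, so the flask stands at 0.955 of it, above the 0.917 I reckoned. At the start of the flask, the forward rate of capture is 0.38 of the forward passing of left-handed substrate into achiral form. For the neighbour flask with 8.00 equiv of partner, the capture ratio scales to 2.45 and the share to 0.645, which gives an estimated crest of 22.3 % from the flask's; that neighbour reaches 22.8 %.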